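**Assumption:** chain carbons are numbered C1 (benzylic) to C16; compounds 1, 5, 9, 10, 14 and 17 are taken as catalogue chemicals (14 is otherwise one step from but-2-ynoic acid with NaI/AcOH).

## Retrosynthetic overview

1. Target ⇐ its aryl TBS ether ⇐ C4–C5 bond by a visible-light, nickel-catalysed reductive acyl–allyl coupling of an (E)-aryl-prenyl carbonate with a (Z)-enoic acid.
2. Allyl carbonate ⇐ aryl Grignard + isoprene monoxide (SN2'); the aryl bromide ⇐ C–H borylation/oxidation of 2-bromo-6-methylanisole.
3. (Z)-Enoic acid ⇐ B-alkyl Suzuki coupling with (Z)-3-iodobut-2-enoic acid (C7–C8) and Weinreb ketone synthesis with a C5 alkoxide-Grignard (C12–C13).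
4. The C11 stereocentre is bought as methyl (S)-3-bromo-2-methylpropanoate (Roche ester series) and carried through zinc insertion/Negishi vinylation.
5. No ring is formed; the only ring, the arene, is bought.

## Route

Step 1
Reactants: 1 2-bromo-6-methylanisole
Product: 3 3-bromo-4-methoxy-5-methylphenol, via aryl pinacol boronate 2 (not isolated)
Conditions: [Ir(OMe)(cod)]2 (1.5 mol%), dtbpy (3 mol%), B2pin2 (1.0 equiv), THF, 80 °C; then KHSO5 (Oxone triple salt 2KHSO5·KHSO4·K2SO4), acetone/H2O, 20 °C
Reagents that add atoms: bis(pinacolato)diboron CC1(C)OB(OC1(C)C)B1OC(C)(C)C(C)(C)O1 (only in intermediate 2); potassium peroxymonosulfate [K+].[O-]S(=O)(=O)OO (phenol oxygen)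
Why: Sterically controlled iridium-catalysed C–H borylation of a 1,2,3-trisubstituted arene takes the only C–H flanked by two hydrogens (para to OMe), and peroxymonosulfate oxidation of the C–B bond gives the phenol in one pot (C–H borylation/oxidation).

Step 2
Reactants: 3 3-bromo-4-methoxy-5-methylphenol
Product: 4 (3-bromo-4-methoxy-5-methylphenoxy)(tert-butyl)dimethylsilane
Conditions: TBSCl, imidazole, DMF, 20 °C
Reagents that add atoms: tert-butyldimethylsilyl chloride CC(C)(C)[Si](C)(C)Cl
Why: Standard phenol silylation; the TBS ether masks the acidic, nucleophilic phenol for the Grignard and allyl-nickel chemistry and comes off under buffered fluoride.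

Step 3
Reactants: 4 (3-bromo-4-methoxy-5-methylphenoxy)(tert-butyl)dimethylsilane; 5 2-methyl-2-vinyloxirane (isoprene monoxide, racemic)
Product: 8 (E)-4-[5-(tert-butyldimethylsilyloxy)-2-methoxy-3-methylphenyl]-2-methylbut-2-en-1-yl methyl carbonate, via aryl Grignard reagent 6 (not isolated), via bromomagnesium allylic alkoxide 7 (not isolated)
Conditions: Mg turnings, LiCl, THF, 40 °C; CuI (10 mol%), 5 (1.2 equiv), −30 °C; then ClCO2Me, −30 → 0 °C; chromatography to remove the minor Z isomer
Reagents that add atoms: magnesium [Mg] (only in intermediates 6 and 7); methyl chloroformate COC(=O)Cl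
Why: Copper-catalysed anti-SN2' opening of the vinyl epoxide by the aryl Grignard gives mainly the (E)-trisubstituted allylic alkoxide (expected about 9:1 E/Z), which is trapped in the same pot as the methyl carbonate.

Step 4
Reactants: 9 methyl (S)-3-bromo-2-methylpropanoate; 10 vinyl bromide
Product: 12 methyl (R)-2-methylpent-4-enoate, via alkylzinc bromide 11 (not isolated)
Conditions: Zn dust (TMSCl/1,2-dibromoethane activated), LiCl, THF, 40 °C; then 10 (1 M in THF), Pd(OAc)2 (2 mol%), SPhos (4 mol%), 20 °C
Reagents that add atoms: zinc [Zn] (only in intermediate 11)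
Why: Zinc insertion gives a β-zincio ester that neither eliminates nor enolises, and Negishi coupling with vinyl bromide adds C8–C9 without touching the bought C11 stereocentre (the descriptor changes from S to R only through CIP priorities).

Step 5
Reactants: 12 methyl (R)-2-methylpent-4-enoate
Product: 13 (2R)-N-methoxy-N,2-dimethylpent-4-enamide
Conditions: MeNH(OMe)·HCl (1.5 equiv), iPrMgCl (3.0 equiv), THF, −20 → 0 °C
Reagents that add atoms: N,O-dimethylhydroxylamine hydrochloride CNOC.Cl
Why: Ester aminolysis by the chloromagnesium amide at low temperature (Weinreb amide formation) is fast and leaves the α-stereocentre intact.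

Step 6
Reactants: 13 (2R)-N-methoxy-N,2-dimethylpent-4-enamide; 14 (Z)-3-iodobut-2-enoic acid
Product: 16 (2Z,7R)-8-[methoxy(methyl)amino]-3,7-dimethyl-8-oxooct-2-enoic acid, via B-alkyl-9-BBN 15 (not isolated)
Conditions: 9-BBN (1.1 equiv B–H), THF, 0 → 20 °C; then 14 (1.1 equiv), Pd(dppf)Cl2 (5 mol%), AsPh3 (5 mol%), K3PO4 (3 M aq, 3.5 equiv), DMF, 20 °C; citric acid work-up
Reagents that add atoms: 9-borabicyclo[3.3.1]nonane B1C2CCCC1CCC2 (only in intermediate 15)
Why: Anti-Markovnikov hydroboration followed by B-alkyl Suzuki–Miyaura coupling forms C7–C8 with retention of the vinyl iodide geometry, so the chain ends up cis to the carboxyl (6Z); the carboxylate and the Weinreb amide are inert.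

Step 7
Reactants: 16 (2Z,7R)-8-[methoxy(methyl)amino]-3,7-dimethyl-8-oxooct-2-enoic acid; 17 4-chloro-2-methylbutan-2-ol
Product: 19 (2Z,7R)-11-hydroxy-3,7,11-trimethyl-8-oxododec-2-enoic acid, via alkoxide Grignard reagent 18 (not isolated)
Conditions: 17, iPrMgCl (1 equiv), THF, −20 °C, then Mg turnings, reflux (gives 18, 2 equiv); 16, iPrMgCl (1.0 equiv), THF, −20 °C, then 18, −20 → 0 °C; cold 10% citric acid
Reagents that add atoms: magnesium [Mg] (only in intermediate 18); isopropylmagnesium chloride CC(C)[Mg]Cl (only in intermediate 18)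
Why: Weinreb ketone synthesis with a Normant-type alkoxide-Grignard: the chelated tetrahedral adduct prevents over-addition and α-epimerisation, the magnesium carboxylate is inert, and the tertiary alcohol is delivered unprotected.

Step 8
Reactants: 8 (E)-4-[5-(tert-butyldimethylsilyloxy)-2-methoxy-3-methylphenyl]-2-methylbut-2-en-1-yl methyl carbonate; 19 (2Z,7R)-11-hydroxy-3,7,11-trimethyl-8-oxododec-2-enoic acid
Product: 21 (2E,6Z,11R)-1-[5-(tert-butyldimethylsilyloxy)-2-methoxy-3-methylphenyl]-15-hydroxy-3,7,11,15-tetramethylhexadeca-2,6-diene-5,12-dione, via mixed methyl carbonic anhydride 20 (not isolated)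
Conditions: 19, dimethyl dicarbonate (1.3 equiv), 2,6-lutidine (1.5 equiv), DMA, 20 °C, 30 min; then 8 (1.5 equiv), NiBr2(dme) (10 mol%), dtbbpy (12 mol%), 4CzIPN (2 mol%), Hantzsch ester (1.5 equiv), degassed, 450 nm LEDs, 20 °C
Reagents that add atoms: dimethyl dicarbonate COC(=O)OC(=O)OC (only in intermediate 20)
Why: Proposed new method: a visible-light nickel-catalysed reductive acyl–allyl cross-electrophile coupling, in which photoreduced 4CzIPN (Hantzsch ester as terminal reductant) generates zerovalent nickel, which ionises carbonate 8 to a syn η3-allyl complex of divalent nickel (E geometry kept); one-electron reduction to the allyl complex of monovalent nickel, oxidative addition into the C(acyl)–O bond of anhydride 20 and reductive elimination from trivalent nickel at the unsubstituted allyl terminus form C4–C5 as the linear β,γ-unsaturated ketone; no free acyl radical is involved, so the (Z)-enoyl unit cannot scramble through a ketenyl radical, and 2,6-lutidine is the only base, so the skipped dienone, C11 and the free tertiary alcohol survive; the closest known reaction types are nickel-catalysed reductive ketone synthesis from in-situ-activated carboxylic acids and alkyl halides with zinc or manganese, nickel-catalysed reductive allylation of aryl halides with allylic carbonates, and nickel/photoredox acylation of alkyltrifluoroborates with acids activated by dimethyl dicarbonate; the acyl–allyl pairing under photochemical reduction has not been shown.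

Step 9
Reactants: 21 (2E,6Z,11R)-1-[5-(tert-butyldimethylsilyloxy)-2-methoxy-3-methylphenyl]-15-hydroxy-3,7,11,15-tetramethylhexadeca-2,6-diene-5,12-dione
Product: 22 (2E,6Z,11R)-15-hydroxy-1-(5-hydroxy-2-methoxy-3-methylphenyl)-3,7,11,15-tetramethylhexadeca-2,6-diene-5,12-dione
Conditions: TBAF (1.2 equiv), AcOH (1.2 equiv), THF, 0 °C
Reagents that add atoms: none
Why: Fluoride cleaves the aryl silyl ether within minutes, and the acetic acid buffer keeps phenoxide and fluoride from isomerising the skipped dienone or epimerising C11 (desilylation).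

## Compound list

1 | 2-bromo-6-methylanisole (1-bromo-2-methoxy-3-methylbenzene) | COc1c(Br)cccc1C | starting material
2 | 2-(3-bromo-4-methoxy-5-methylphenyl)-4,4,5,5-tetramethyl-1,3,2-dioxaborolane | COc1c(Br)cc(cc1C)B1OC(C)(C)C(C)(C)O1 | intermediate
3 | 3-bromo-4-methoxy-5-methylphenol | COc1c(Br)cc(O)cc1C | intermediate
4 | (3-bromo-4-methoxy-5-methylphenoxy)(tert-butyl)dimethylsilane | COc1c(Br)cc(O[Si](C)(C)C(C)(C)C)cc1C | intermediate
5 | 2-methyl-2-vinyloxirane (isoprene monoxide, racemic) | CC1(CO1)C=C | starting material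
6 | [5-(tert-butyldimethylsilyloxy)-2-methoxy-3-methylphenyl]magnesium bromide | COc1c([Mg]Br)cc(O[Si](C)(C)C(C)(C)C)cc1C | intermediate
7 | bromomagnesium (E)-4-[5-(tert-butyldimethylsilyloxy)-2-methoxy-3-methylphenyl]-2-methylbut-2-en-1-olate | COc1c(C)cc(O[Si](C)(C)C(C)(C)C)cc1C/C=C(\C)CO[Mg]Br | intermediate
8 | (E)-4-[5-(tert-butyldimethylsilyloxy)-2-methoxy-3-methylphenyl]-2-methylbut-2-en-1-yl methyl carbonate | COc1c(C)cc(O[Si](C)(C)C(C)(C)C)cc1C/C=C(\C)COC(=O)OC | intermediate
9 | methyl (S)-3-bromo-2-methylpropanoate | BrC[C@@H](C)C(=O)OC | starting material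
10 | vinyl bromide | C=CBr | starting material
11 | bromo[(2S)-3-methoxy-2-methyl-3-oxopropyl]zinc | Br[Zn]C[C@@H](C)C(=O)OC | intermediate
12 | methyl (R)-2-methylpent-4-enoate | C=CC[C@@H](C)C(=O)OC | intermediate
13 | (2R)-N-methoxy-N,2-dimethylpent-4-enamide | C=CC[C@@H](C)C(=O)N(C)OC | intermediate
14 | (Z)-3-iodobut-2-enoic acid | OC(=O)/C=C(/C)I | starting material
15 | (2R)-5-(9-borabicyclo[3.3.1]nonan-9-yl)-N-methoxy-N,2-dimethylpentanamide | B1(CCC[C@@H](C)C(=O)N(C)OC)C2CCCC1CCC2 | intermediate
16 | (2Z,7R)-8-[methoxy(methyl)amino]-3,7-dimethyl-8-oxooct-2-enoic acid | OC(=O)/C=C(/C)CCC[C@@H](C)C(=O)N(C)OC | intermediate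
17 | 4-chloro-2-methylbutan-2-ol | CC(C)(O)CCCl | starting material
18 | chloro[3-(chloromagnesiooxy)-3-methylbutyl]magnesium | CC(C)(CC[Mg]Cl)O[Mg]Cl | intermediate
19 | (2Z,7R)-11-hydroxy-3,7,11-trimethyl-8-oxododec-2-enoic acid | OC(=O)/C=C(/C)CCC[C@@H](C)C(=O)CCC(C)(C)O | intermediate
20 | (2Z,7R)-11-hydroxy-3,7,11-trimethyl-8-oxododec-2-enoic methyl carbonic anhydride | COC(=O)OC(=O)/C=C(/C)CCC[C@@H](C)C(=O)CCC(C)(C)O | intermediate
21 | (2E,6Z,11R)-1-[5-(tert-butyldimethylsilyloxy)-2-methoxy-3-methylphenyl]-15-hydroxy-3,7,11,15-tetramethylhexadeca-2,6-diene-5,12-dione | COc1c(C)cc(O[Si](C)(C)C(C)(C)C)cc1C/C=C(\C)CC(=O)/C=C(/C)CCC[C@@H](C)C(=O)CCC(C)(C)O | intermediate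
22 | (2E,6Z,11R)-15-hydroxy-1-(5-hydroxy-2-methoxy-3-methylphenyl)-3,7,11,15-tetramethylhexadeca-2,6-diene-5,12-dione | COc1c(C)cc(O)cc1C/C=C(\C)CC(=O)/C=C(/C)CCC[C@@H](C)C(=O)CCC(C)(C)O | target

## Step count and risks

Total step count: 9. Longest linear sequence: 6 (steps 4, 5, 6, 7, 8, 9).

**Step 8 (the proposed new coupling).** Likely failure modes are allyl–allyl homocoupling, some branched (C2-acylated) isomer, reversible O-allylation of the carboxylate, and nickel hydride migration of the C2 alkene into conjugation. The fallback uses known chemistry, sets out from 8 and 19 and returns to the route at 21. Carbonate 8 is stannylated with Bu3SnSnBu3 and Pd(PPh3)4 (THF, 50 °C) to give the allylstannane tributyl[(E)-4-[5-(tert-butyldimethylsilyloxy)-2-methoxy-3-methylphenyl]-2-methylbut-2-en-1-yl]stannane F1. Acid 19 is converted with PhSSPh/PBu3 (CH2Cl2, 20 °C) into the thiol ester S-phenyl (2Z,7R)-11-hydroxy-3,7,11-trimethyl-8-oxododec-2-enethioate F2. F1 and F2 are then joined by the neutral palladium-catalysed, copper-mediated thiol ester–organostannane ketone synthesis (Pd2(dba)3, tri(2-furyl)phosphine, CuO2PPh2, THF, 50 °C). This tolerates the ketone and free alcohol and should couple at the less hindered allyl terminus, giving 21.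

**Step 3 (SN2' opening).** The E/Z ratio and some direct epoxide opening may make purification of 8 costly. The fallback sets out from Grignard reagent 6 and returns at 8. Reagent 6 is prenylated with 1-bromo-3-methylbut-2-ene (CuI cat., THF, 0 °C) to give tert-butyl[4-methoxy-3-methyl-5-(3-methylbut-2-en-1-yl)phenoxy]dimethylsilane F3. Allylic oxidation with SeO2 (cat.)/tBuOOH (CH2Cl2, 20 °C, then NaBH4 to reduce any enal) attacks only the (E)-methyl group and gives (E)-4-[5-(tert-butyldimethylsilyloxy)-2-methoxy-3-methylphenyl]-2-methylbut-2-en-1-ol F4 as a single geometric isomer. ClCO2Me/pyridine then gives 8.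

**Step 7 (alkoxide-Grignard addition).** Formation of the doubly magnesiated reagent 18 and its addition to a carboxylate-bearing, poorly soluble Weinreb amide may be sluggish. The fallback sets out from 16 and returns at 19. Amide 16 (iPrMgCl, then CH2=CHMgBr, THF, −20 °C, inverse quench into cold dilute HCl to prevent amine conjugate addition) gives the vinyl ketone (2Z,7R)-3,7-dimethyl-8-oxodeca-2,9-dienoic acid F5. Photocatalytic hydrogen-atom abstraction from 2-propanol ((nBu4N)4[W10O32], 2 mol%, 2-propanol/MeCN, 390 nm, 20 °C) then generates the 2-hydroxyprop-2-yl radical. This nucleophilic radical adds to the unsubstituted enone terminus, much faster than to the β,β-disubstituted enoic acid, and gives 19 directly.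

Further compounds
F1 | step 8 | tributyl[(E)-4-[5-(tert-butyldimethylsilyloxy)-2-methoxy-3-methylphenyl]-2-methylbut-2-en-1-yl]stannane | COc1c(C)cc(O[Si](C)(C)C(C)(C)C)cc1C/C=C(\C)C[Sn](CCCC)(CCCC)CCCC
F2 | step 8 | S-phenyl (2Z,7R)-11-hydroxy-3,7,11-trimethyl-8-oxododec-2-enethioate | O=C(Sc1ccccc1)/C=C(/C)CCC[C@@H](C)C(=O)CCC(C)(C)O
F3 | step 3 | tert-butyl[4-methoxy-3-methyl-5-(3-methylbut-2-en-1-yl)phenoxy]dimethylsilane | COc1c(C)cc(O[Si](C)(C)C(C)(C)C)cc1CC=C(C)C
F4 | step 3 | (E)-4-[5-(tert-butyldimethylsilyloxy)-2-methoxy-3-methylphenyl]-2-methylbut-2-en-1-ol | COc1c(C)cc(O[Si](C)(C)C(C)(C)C)cc1C/C=C(\C)CO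
F5 | step 7 | (2Z,7R)-3,7-dimethyl-8-oxodeca-2,9-dienoic acid | OC(=O)/C=C(/C)CCC[C@@H](C)C(=O)C=C
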